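**Retrosynthetic overview**

1. Target 18 ⇐ tert-butyl ester 17 ⇐ saturated acid 16, where a carboxylate-directed Pd β,γ-dehydrogenation introduces C6=C7 last and leaves C8 untouched; 16 ⇐ aldehyde 15.
2. 15 ⇐ acyclic (2E,6Z,10E)-tetraene 12 by one proton-initiated, chair–chair cation–olefin bicyclization (ring A by C4–C5, ring B by C9–C10, head to tail as in the diterpene cyclase). It is ended by a 1,2-hydride shift from the CH2OMe group on the last alkene, which delivers C17 as the aldehyde.
3. 12 ⇐ acetoxymethyl ketone 10 + stabilised ylide 11 (E-enoate); 10 ⇐ ester 8 by one-carbon homologation and acetate displacement.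
4. 8 ⇐ methoxymethyl ketone 5 + ylide 7 (Z-selective α-alkoxy-ketone Wittig); 5 ⇐ geranyl bromide 1 + methyl 4-methoxyacetoacetate 2.
5. Rings A and B close in the same step (12 → 15). Labdane numbering is used for ring positions: C4 = CMe2, C5/C10 = ring fusion, C8 = carboxyl-bearing carbon, C9 = side-chain carbon, C17 = ring carboxyl carbon.

The IDPi acid used in step 5 is whichever antipode gives the required ent-labdane series (5R,9R,10S).

**Route**

Step 1
Reactants: 1 geranyl bromide; 2 methyl 4-methoxy-3-oxobutanoate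
Product: 5 (E)-1-methoxy-6,10-dimethylundeca-5,9-dien-2-one, via alkylated keto ester 3 (not isolated), via keto acid 4 (not isolated)
Conditions: NaH, THF, 0 °C; 1, 0 °C→rt; then 2 M NaOH, MeOH, rt; then HCl to pH 2, 50 °C
Reagents that add atoms: none
Why: Acetoacetic ester synthesis: SN2 C-alkylation of the β-keto ester enolate by the allylic bromide (E-alkene untouched), then ketonic hydrolysis and decarboxylation in the same pot.

Step 2
Reactants: 5 (E)-1-methoxy-6,10-dimethylundeca-5,9-dien-2-one; 6 (4-ethoxy-4-oxobutyl)triphenylphosphonium bromide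
Product: 8 ethyl (4Z,8E)-5-(methoxymethyl)-9,13-dimethyltetradeca-4,8,12-trienoate, via phosphonium ylide 7 (not isolated)
Conditions: 6, KHMDS, THF, −78→0 °C; then 5, THF/HMPA, −78 °C→rt
Reagents that add atoms: none
Why: Still-type Wittig olefination of an α-alkoxy ketone with a salt-free non-stabilised ylide, which places the ylide substituent cis to the CH2OMe group (Z); the minor E isomer is removed by chromatography.

Step 3
Reactants: 8 ethyl (4Z,8E)-5-(methoxymethyl)-9,13-dimethyltetradeca-4,8,12-trienoate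
Product: 10 (5Z,9E)-6-(methoxymethyl)-10,14-dimethyl-2-oxopentadeca-5,9,13-trien-1-yl acetate, via chloromethyl ketone 9 (not isolated)
Conditions: ICH2Cl, MeLi·LiBr, THF/Et2O, −78 °C; AcOH, −78 °C; then KOAc, NaI (cat.), DMF, 40 °C
Reagents that add atoms: chloroiodomethane ClCI; potassium acetate CC(=O)[O-].[K+]
Why: Chloromethyllithium adds once to the ester (the tetrahedral adduct is stable at −78 °C) to give the chloromethyl ketone on quench, and the activated α-chloride is displaced by acetate (SN2); no stereocentre is involved.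

Step 4
Reactants: 10 (5Z,9E)-6-(methoxymethyl)-10,14-dimethyl-2-oxopentadeca-5,9,13-trien-1-yl acetate; 11 tert-butyl (triphenylphosphoranylidene)acetate
Product: 12 tert-butyl (2E,6Z,10E)-3-(acetoxymethyl)-7-(methoxymethyl)-11,15-dimethylhexadeca-2,6,10,14-tetraenoate
Conditions: 11, toluene, 90 °C
Reagents that add atoms: none
Why: Wittig reaction of a stabilised ylide with an α-acyloxy ketone, which places the ester trans to the oxygen-bearing CH2 (E-enoate, chain cis to the ester) as with acetoxyacetone; the minor 2Z isomer is separated.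

Step 5
Reactants: 12 tert-butyl (2E,6Z,10E)-3-(acetoxymethyl)-7-(methoxymethyl)-11,15-dimethylhexadeca-2,6,10,14-tetraenoate
Product: 15 tert-butyl (E)-3-(acetoxymethyl)-5-[(1R,2S,4aR,8aS)-2-formyl-5,5,8a-trimethyldecahydronaphthalen-1-yl]pent-2-enoate, via O-methyl oxocarbenium ion 13 (not isolated), via C8-epimeric axial aldehyde 14 (not isolated)
Conditions: IDPi (confined chiral imidodiphosphorimidate acid, 5 mol%, antipode giving the (1R,4aR,8aS)-decalin), (CF3)3COH, −20 °C; aq. NaHCO3; then DBU (10 mol%), CH2Cl2, rt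
Reagents that add atoms: water O
Why: Proposed new method: the confined chiral acid protonates the terminal isopropylidene alkene and the chain folds chair–chair so that C4–C5 and C9–C10 form anti across each alkene (E-alkene gives the trans ring fusion, the Z-allylic ether geometry puts the side chain equatorial and cis to the angular methyl), with the catalyst antipode fixing the absolute sense at C5, C9 and C10; the tertiary C8 cation is quenched by a 1,2-hydride shift from the adjacent CH2OMe (semipinacol/Prins–pinacol-type termination) to an oxocarbenium ion that water hydrolyses to the aldehyde, and DBU then equilibrates the epimerisable C8 to the equatorial formyl group trans to the side chain; the closest known reactions are the IDPi-catalysed bicyclization of homofarnesol to ambrox and acid-mediated Prins–pinacol terminations.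

Step 6
Reactants: 15 tert-butyl (E)-3-(acetoxymethyl)-5-[(1R,2S,4aR,8aS)-2-formyl-5,5,8a-trimethyldecahydronaphthalen-1-yl]pent-2-enoate
Product: 16 (1R,2S,4aR,8aS)-1-[(E)-3-(acetoxymethyl)-5-tert-butoxy-5-oxopent-3-en-1-yl]-5,5,8a-trimethyldecahydronaphthalene-2-carboxylic acid
Conditions: NaClO2, NaH2PO4, 2-methyl-2-butene, t-BuOH/H2O, rt
Reagents that add atoms: sodium chlorite [Na+].[O-]Cl=O
Why: Pinnick oxidation converts the hindered aldehyde to the acid under buffered, non-enolising conditions, so C8 keeps its configuration.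

Step 7
Reactants: 16 (1R,2S,4aR,8aS)-1-[(E)-3-(acetoxymethyl)-5-tert-butoxy-5-oxopent-3-en-1-yl]-5,5,8a-trimethyldecahydronaphthalene-2-carboxylic acid
Product: 17 (1R,2S,4aR,8aS)-1-[(E)-3-(acetoxymethyl)-5-tert-butoxy-5-oxopent-3-en-1-yl]-5,5,8a-trimethyl-1,2,4a,5,6,7,8,8a-octahydronaphthalene-2-carboxylic acid
Conditions: Pd(OAc)2 (10 mol%), bidentate pyridine–pyridone ligand (12 mol%), Ag2CO3 (2 equiv), HFIP, 100 °C
Reagents that add atoms: none
Why: Ligand-enabled, carboxylate-directed Pd(II) β-methylene C–H activation at C7 followed by β-hydride elimination (β,γ-dehydrogenation of a free aliphatic acid); palladium on C7 is cis to the carboxyl, so H-8 is anti and the only syn β-hydrogen is on C6, which forces the C6=C7 alkene and leaves the C8 stereocentre untouched.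

Step 8
Reactants: 17 (1R,2S,4aR,8aS)-1-[(E)-3-(acetoxymethyl)-5-tert-butoxy-5-oxopent-3-en-1-yl]-5,5,8a-trimethyl-1,2,4a,5,6,7,8,8a-octahydronaphthalene-2-carboxylic acid
Product: 18 (1R,2S,4aR,8aS)-1-[(E)-3-(acetoxymethyl)-4-carboxybut-3-en-1-yl]-5,5,8a-trimethyl-1,2,4a,5,6,7,8,8a-octahydronaphthalene-2-carboxylic acid (target)
Conditions: TFA, CH2Cl2, 0 °C→rt
Reagents that add atoms: none
Why: Acidolysis of the tert-butyl ester (E1 loss of isobutene) frees the second acid without base, so the allylic acetate survives and the β,γ-unsaturated acid is neither epimerised nor conjugated.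

**Compound list**

1 | geranyl bromide, (E)-1-bromo-3,7-dimethylocta-2,6-diene | BrC/C=C(\C)CCC=C(C)C | starting material
2 | methyl 4-methoxy-3-oxobutanoate | COCC(=O)CC(=O)OC | starting material
3 | methyl (E)-2-(2-methoxyacetyl)-5,9-dimethyldeca-4,8-dienoate (racemic, not isolated) | COCC(=O)C(C/C=C(\C)CCC=C(C)C)C(=O)OC | intermediate
4 | (E)-2-(2-methoxyacetyl)-5,9-dimethyldeca-4,8-dienoic acid (racemic, not isolated) | COCC(=O)C(C/C=C(\C)CCC=C(C)C)C(=O)O | intermediate
5 | (E)-1-methoxy-6,10-dimethylundeca-5,9-dien-2-one | COCC(=O)CC/C=C(\C)CCC=C(C)C | intermediate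
6 | (4-ethoxy-4-oxobutyl)triphenylphosphonium bromide | CCOC(=O)CCC[P+](c1ccccc1)(c2ccccc2)c3ccccc3.[Br-] | starting material
7 | ethyl 4-(triphenyl-λ5-phosphanylidene)butanoate (ylide, not isolated) | CCOC(=O)CCC=P(c1ccccc1)(c2ccccc2)c3ccccc3 | intermediate
8 | ethyl (4Z,8E)-5-(methoxymethyl)-9,13-dimethyltetradeca-4,8,12-trienoate | CCOC(=O)CC/C=C(\COC)CC/C=C(\C)CCC=C(C)C | intermediate
9 | (5Z,9E)-1-chloro-6-(methoxymethyl)-10,14-dimethylpentadeca-5,9,13-trien-2-one (not isolated) | ClCC(=O)CC/C=C(\COC)CC/C=C(\C)CCC=C(C)C | intermediate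
10 | (5Z,9E)-6-(methoxymethyl)-10,14-dimethyl-2-oxopentadeca-5,9,13-trien-1-yl acetate | CC(=O)OCC(=O)CC/C=C(\COC)CC/C=C(\C)CCC=C(C)C | intermediate
11 | tert-butyl (triphenylphosphoranylidene)acetate | CC(C)(C)OC(=O)C=P(c1ccccc1)(c2ccccc2)c3ccccc3 | starting material
12 | tert-butyl (2E,6Z,10E)-3-(acetoxymethyl)-7-(methoxymethyl)-11,15-dimethylhexadeca-2,6,10,14-tetraenoate | CC(=O)OC/C(=C/C(=O)OC(C)(C)C)CC/C=C(\COC)CC/C=C(\C)CCC=C(C)C | intermediate
13 | O-methyl oxocarbenium ion of the bicyclic C8-axial aldehyde, as its IDPi salt (not isolated) | CC(=O)OC/C(=C/C(=O)OC(C)(C)C)CC[C@@H]1[C@H](C=[O+]C)CC[C@@H]2C(C)(C)CCC[C@@]12C | intermediate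
14 | tert-butyl (E)-3-(acetoxymethyl)-5-[(1R,2R,4aR,8aS)-2-formyl-5,5,8a-trimethyldecahydronaphthalen-1-yl]pent-2-enoate (axial CHO, not isolated) | CC(=O)OC/C(=C/C(=O)OC(C)(C)C)CC[C@@H]1[C@H](C=O)CC[C@@H]2C(C)(C)CCC[C@@]12C | intermediate
15 | tert-butyl (E)-3-(acetoxymethyl)-5-[(1R,2S,4aR,8aS)-2-formyl-5,5,8a-trimethyldecahydronaphthalen-1-yl]pent-2-enoate | CC(=O)OC/C(=C/C(=O)OC(C)(C)C)CC[C@@H]1[C@@H](C=O)CC[C@@H]2C(C)(C)CCC[C@@]12C | intermediate
16 | (1R,2S,4aR,8aS)-1-[(E)-3-(acetoxymethyl)-5-tert-butoxy-5-oxopent-3-en-1-yl]-5,5,8a-trimethyldecahydronaphthalene-2-carboxylic acid | CC(=O)OC/C(=C/C(=O)OC(C)(C)C)CC[C@@H]1[C@@H](C(=O)O)CC[C@@H]2C(C)(C)CCC[C@@]12C | intermediate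
17 | (1R,2S,4aR,8aS)-1-[(E)-3-(acetoxymethyl)-5-tert-butoxy-5-oxopent-3-en-1-yl]-5,5,8a-trimethyl-1,2,4a,5,6,7,8,8a-octahydronaphthalene-2-carboxylic acid | CC(=O)OC/C(=C/C(=O)OC(C)(C)C)CC[C@@H]1[C@@H](C(=O)O)C=C[C@@H]2C(C)(C)CCC[C@@]12C | intermediate
18 | (1R,2S,4aR,8aS)-1-[(E)-3-(acetoxymethyl)-4-carboxybut-3-en-1-yl]-5,5,8a-trimethyl-1,2,4a,5,6,7,8,8a-octahydronaphthalene-2-carboxylic acid (CNP0108723.1) | CC(=O)OC/C(=C/C(=O)O)CC[C@@H]1[C@@H](C(=O)O)C=C[C@@H]2C(C)(C)CCC[C@@]12C | target

**Step count**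

Total steps: 8. Longest linear sequence: 8 (1 → 5 → 8 → 10 → 12 → 15 → 16 → 17 → 18).

**Steps most likely to fail, and fallbacks**

Step 5 is the largest risk. The enantioselectivity on this chain is unproven, the allylic methyl ether may ionise or slow closure of ring B, proton loss may compete with the hydride shift, and the tert-butyl ester may partly cleave. The fallback replaces catalyst control by an epoxide stereocentre and sets out from 12. Shi epoxidation (D-fructose-derived ketone, Oxone, pH 10.5, 0 °C, partial conversion, separation from the internal epoxide) gives the terminal epoxide tert-butyl (2E,6Z,10E)-3-(acetoxymethyl)-13-[(2R)-3,3-dimethyloxiran-2-yl]-7-(methoxymethyl)-11-methyltrideca-2,6,10-trienoate F1. MeAlCl2 in CH2Cl2 at −78 °C, aqueous work-up and DBU then give the 3-hydroxy analogue of 15 with equatorial OH on the ring carbon next to CMe2 F2, the epoxide centre dictating the chair–chair folding. 1,1′-Thiocarbonyldiimidazole converts it into the O-imidazolylthiocarbonyl derivative F3, and Bu3SnH/AIBN (Barton–McCombie) removes the oxygen and comes back to the route at 15.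

Step 7 is the second risk. β,γ-Dehydrogenation on a hindered decalin acid may be slow, the new alkene may migrate, and Pd(0) may attack the allylic acetate. The fallback sets out from 15 and uses a conjugate addition and syn-elimination sequence. IBX in DMSO at 65 °C gives the ring-conjugated enal F4 (C7=C8). PhSeH (from PhSeSePh/NaBH4, EtOH, AcOH) adds to it axially, and thermodynamic protonation gives the 7-phenylselanyl aldehyde F5 with selenium cis to the equatorial formyl group. H2O2/pyridine gives the selenoxide F6, whose only syn hydrogen is on C6, so it eliminates to the β,γ-unsaturated aldehyde F7. Pinnick oxidation of F7 comes back to the route at 17.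

Step 4 is the third risk, because the E/Z ratio with a ketone flanked by CH2OAc and a long alkyl chain may be modest. The fallback sets out from 8 and fixes the geometry by a stereospecific coupling. Crossed Claisen condensation with the lithium enolate of tert-butyl acetate gives the β-keto ester tert-butyl (6Z,10E)-7-(methoxymethyl)-11,15-dimethyl-3-oxohexadeca-6,10,14-trienoate F8. Aqueous Me4NOH/Tf2O gives the (E)-enol triflate F9 with the triflate trans to the ester. Suzuki–Miyaura coupling with potassium (acetoxymethyl)trifluoroborate (Pd/RuPhos, K2CO3, dioxane/H2O), with loss of the acetyl group under the basic conditions, gives the (E)-hydroxymethyl enoate F10 with retention of geometry. Ac2O/pyridine then comes back to the route at 12.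

**Further compounds**

F1 | step 5 | tert-butyl (2E,6Z,10E)-3-(acetoxymethyl)-13-[(2R)-3,3-dimethyloxiran-2-yl]-7-(methoxymethyl)-11-methyltrideca-2,6,10-trienoate | CC(=O)OC/C(=C/C(=O)OC(C)(C)C)CC/C=C(\COC)CC/C=C(\C)CC[C@H]1OC1(C)C
F2 | step 5 | 3-hydroxy analogue of 15 (labdane C3, R, OH equatorial) | CC(=O)OC/C(=C/C(=O)OC(C)(C)C)CC[C@@H]1[C@@H](C=O)CC[C@@H]2C(C)(C)[C@H](O)CC[C@@]12C
F3 | step 5 | O-(imidazol-1-ylthiocarbonyl) derivative of F2 | CC(=O)OC/C(=C/C(=O)OC(C)(C)C)CC[C@@H]1[C@@H](C=O)CC[C@@H]2C(C)(C)[C@H](OC(=S)n3ccnc3)CC[C@@]12C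
F4 | step 7 | ring-conjugated enal (C7=C8) derived from 15 | CC(=O)OC/C(=C/C(=O)OC(C)(C)C)CC[C@@H]1C(C=O)=CC[C@@H]2C(C)(C)CCC[C@@]12C
F5 | step 7 | 7-phenylselanyl aldehyde (Se axial, cis to the equatorial CHO) | CC(=O)OC/C(=C/C(=O)OC(C)(C)C)CC[C@@H]1[C@@H](C=O)[C@@H]([Se]c3ccccc3)C[C@@H]2C(C)(C)CCC[C@@]12C
F6 | step 7 | selenoxide of F5 | CC(=O)OC/C(=C/C(=O)OC(C)(C)C)CC[C@@H]1[C@@H](C=O)[C@@H]([Se](=O)c3ccccc3)C[C@@H]2C(C)(C)CCC[C@@]12C
F7 | step 7 | β,γ-unsaturated aldehyde (C6=C7) corresponding to 17 | CC(=O)OC/C(=C/C(=O)OC(C)(C)C)CC[C@@H]1[C@@H](C=O)C=C[C@@H]2C(C)(C)CCC[C@@]12C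
F8 | step 4 | tert-butyl (6Z,10E)-7-(methoxymethyl)-11,15-dimethyl-3-oxohexadeca-6,10,14-trienoate | CC(C)(C)OC(=O)CC(=O)CC/C=C(\COC)CC/C=C(\C)CCC=C(C)C
F9 | step 4 | tert-butyl (2E,6Z,10E)-7-(methoxymethyl)-11,15-dimethyl-3-(trifluoromethylsulfonyloxy)hexadeca-2,6,10,14-tetraenoate | CC(C)(C)OC(=O)/C=C(/OS(=O)(=O)C(F)(F)F)CC/C=C(\COC)CC/C=C(\C)CCC=C(C)C
F10 | step 4 | tert-butyl (2E,6Z,10E)-3-(hydroxymethyl)-7-(methoxymethyl)-11,15-dimethylhexadeca-2,6,10,14-tetraenoate | OC/C(=C/C(=O)OC(C)(C)C)CC/C=C(\COC)CC/C=C(\C)CCC=C(C)C
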